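**Retrosynthetic overview**
1. The aryl–C(quaternary) bond is made last. The enedione enolate adds across the ring to a tethered benzoquinone, which closes the five-membered ring C and completes the bicyclo[3.2.1] core.
2. Key disconnection: the cyclohex-2-ene-1,4-dione (ring A) comes from a one-carbon ring expansion of a cis-hydrindene-1,3-dione. The expansion is a 1,2-acyl shift through a zinc cyclopropanolate.
3. The angular prenyl group is put on at the contracted stage, because the five-membered dione cannot aromatise. A vinylogous ester leaves only one position that can be deprotonated.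
4. Ring B comes from the aryl diene and cyclopent-4-ene-1,3-dione. This "contracted quinone" has a single C=C, so the site-selectivity problem of prenylbenzoquinone does not arise.
5. Order of ring formation: arene (given), then ring B together with the five-membered proto-ring A, then ring A by expansion, then ring C.

For BINOL/TiCl2(OiPr)2 in step 3 and in the step 6 fallback, whichever BINOL enantiomer gives the drawn configuration is used in each case.

**Step 1**
Reactants: 1 hydroquinone
Product: 2 1,4-dimethoxybenzene
Conditions: MeI, K2CO3, acetone, reflux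
Reagents that add atoms: iodomethane, CI
Why: Williamson O-methylation masks both phenols, provides the directing groups for lithiation, and creates no stereocentre.

**Step 2**
Reactants: 2 1,4-dimethoxybenzene; 3 3-methylbut-2-enal
Product: 6 (E)-1-(2,5-dimethoxyphenyl)-3-methylbuta-1,3-diene, via aryllithium 4 (not isolated), via allylic alcohol 5 (not isolated)
Conditions: n-BuLi, TMEDA, Et2O, 0 °C to rt; 3, −78 °C; H2O; crude 5, PPTS (5 mol %), toluene, 60 °C
Reagents that add atoms: none
Why: Directed ortho-lithiation and 1,2-addition give a doubly activated carbinol, and acid-catalysed 1,4-dehydration (E1) of it gives the conjugated E-diene.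

**Step 3**
Reactants: 6 aryl diene; 7 cyclopent-4-ene-1,3-dione
Product: 8 cis-fused endo adduct, 4-(2,5-dimethoxyphenyl)-6-methyl-3a,4,7,7a-tetrahydroindene-1,3-dione (aryl cis to both carbonyl carbons)
Conditions: BINOL (12 mol %, enantiomer chosen for the configuration of 8), TiCl2(OiPr)2 (10 mol %), CH2Cl2, −30 °C
Reagents that add atoms: none
Why: This is a catalytic enantioselective Diels–Alder reaction on a symmetric ene-dione with one C=C, so there is no regio- or site issue; the endo rule sets aryl cis to the carbonyls and the chiral titanium Lewis acid sets the absolute configuration of the benzylic carbon and both ring-fusion carbons.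

**Step 4**
Reactants: 8 endo adduct
Product: 9 7-(2,5-dimethoxyphenyl)-3-isobutoxy-5-methyl-3a,4,7,7a-tetrahydroinden-1-one (ketone next to the aryl-bearing side, enol ether on the CH2 side)
Conditions: i-BuOH, p-TsOH·H2O (5 mol %), toluene, Dean–Stark
Reagents that add atoms: 2-methylpropan-1-ol, CC(C)CO
Why: Equilibrating vinylogous ester formation (the Stork–Danheiser substrate) places the bulky alkoxy group on the less hindered carbonyl, removes the acidic C-2 proton and leaves the stereocentres untouched.

**Step 5**
Reactants: 9 vinylogous ester; 10 1-bromo-3-methylbut-2-ene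
Product: 13 4-(2,5-dimethoxyphenyl)-6-methyl-3a-(3-methylbut-2-enyl)-3a,4,7,7a-tetrahydroindene-1,3-dione, via lithium enolate 11 (not isolated), via prenylated vinylogous ester 12 (not isolated)
Conditions: LiN(iPr)2, THF, −78 °C; 10, DMPU, −78 to −20 °C; then 2 M HCl, THF, 40 °C
Reagents that add atoms: water, O
Why: Kinetic α′-deprotonation (Stork–Danheiser alkylation) can only occur at the ring-fusion carbon next to the ketone, and prenyl bromide enters on the convex face anti to the aryl group, which sets the quaternary centre with prenyl trans to aryl and keeps the cis ring fusion.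

**Step 6 (key step)**
Reactants: 13 angular prenyl 1,3-dione; 14 iodoform
Product: 18 5-(2,5-dimethoxyphenyl)-7-methyl-4a-(3-methylbut-2-enyl)-4a,5,8,8a-tetrahydronaphthalene-1,4-dione, via ethylzinc enolate 15 (not isolated), via iodocyclopropanolate 16 (not isolated), via iodo zinc enolate 17 (not isolated)
Conditions: Et2Zn (1.1 equiv), CH2Cl2, −20 °C; then EtZnCHI2 (preformed from Et2Zn 1.1 equiv and CHI3 1.1 equiv), −20 to 0 °C
Reagents that add atoms: none
Why: Proposed new method: the zinc enolate is alkylated at C-2 by the iodocarbenoid, the resulting C–Zn carbon closes onto a flanking carbonyl to give a donor–acceptor cyclopropanolate, and fragmentation of the internal bond (a net 1,2-acyl shift, five- to six-membered ring) followed by β-loss of zinc iodide gives the ene-1,4-dione directly; either carbonyl leads to the same product, no stereocentre is touched, and the anionic enolate should outrun the neutral trisubstituted alkenes for one equivalent of carbenoid; the closest known reaction type is the zinc-carbenoid chain extension of acyclic β-dicarbonyl compounds, which has not been shown as a ring expansion of cyclic 1,3-diones or with a CHI carbenoid.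

**Step 7**
Reactants: 18 enedione dimethyl ether
Product: 19 2-[7-methyl-1,4-dioxo-4a-(3-methylbut-2-enyl)-1,4,4a,5,8,8a-hexahydronaphthalen-5-yl]cyclohexa-2,5-diene-1,4-dione
Conditions: (NH4)2Ce(NO3)6 (2.2 equiv), MeCN–H2O, 0 °C
Reagents that add atoms: water, O
Why: Oxidative demethylation of the 1,4-dimethoxyarene gives the quinone without affecting the enedione, the trisubstituted alkenes or the stereocentres.

**Step 8**
Reactants: 19 quinone
Product: 20 target
Conditions: DBU (20 mol %), degassed THF, 0 °C to rt, argon
Reagents that add atoms: none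
Why: The only enolisable carbon (C-8a) undergoes an intramolecular Michael addition to the quinone carbon ortho to the tether, on the face that carries the quinone, and tautomerisation to the hydroquinone sets the second quaternary centre under full control of the two existing centres.

**Compound list**
1 | hydroquinone | Oc1ccc(O)cc1 | starting material
2 | 1,4-dimethoxybenzene | COc1ccc(OC)cc1 | intermediate
3 | 3-methylbut-2-enal | CC(C)=CC=O | starting material
4 | 2,5-dimethoxyphenyllithium | [Li]c1cc(OC)ccc1OC | intermediate
5 | 1-(2,5-dimethoxyphenyl)-3-methylbut-2-en-1-ol (racemic) | CC(C)=CC(O)c1cc(OC)ccc1OC | intermediate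
6 | (E)-1-(2,5-dimethoxyphenyl)-3-methylbuta-1,3-diene | C=C(C)/C=C/c1cc(OC)ccc1OC | intermediate
7 | cyclopent-4-ene-1,3-dione | O=C1C=CC(=O)C1 | starting material
8 | endo adduct, cis-fused, aryl cis to the carbonyls | [C@@H]12C(=O)CC(=O)[C@@H]1CC(C)=C[C@@H]2c1cc(OC)ccc1OC | intermediate
9 | isobutyl vinylogous ester (ketone beside the aryl-bearing side) | [C@@H]12C(=O)C=C(OCC(C)C)[C@@H]1CC(C)=C[C@@H]2c1cc(OC)ccc1OC | intermediate
10 | 1-bromo-3-methylbut-2-ene | CC(C)=CCBr | starting material
11 | cross-conjugated lithium enolate of 9 | [Li]OC1=C2[C@@H](c3cc(OC)ccc3OC)C=C(C)C[C@H]2C(OCC(C)C)=C1 | intermediate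
12 | angular prenyl vinylogous ester | CC(C)=CC[C@@]12C(=O)C=C(OCC(C)C)[C@@H]1CC(C)=C[C@@H]2c1cc(OC)ccc1OC | intermediate
13 | angular prenyl hydrindene-1,3-dione (prenyl trans to aryl, cis-fused) | CC(C)=CC[C@@]12C(=O)CC(=O)[C@@H]1CC(C)=C[C@@H]2c1cc(OC)ccc1OC | intermediate
14 | iodoform | IC(I)I | starting material
15 | ethylzinc enolate of 13 | CC(C)=CC[C@@]12C(=O)C=C(O[Zn]CC)[C@@H]1CC(C)=C[C@@H]2c1cc(OC)ccc1OC | intermediate
16 | iodocyclopropanolate (bicyclo[3.1.0] zinc alkoxide) | CC(C)=CC[C@@]12C(=O)C3C(I)C3(O[Zn]CC)[C@@H]1CC(C)=C[C@@H]2c1cc(OC)ccc1OC | intermediate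
17 | ring-expanded β-iodo zinc enolate | CC(C)=CC[C@@]12C(O[Zn]CC)=CC(I)C(=O)[C@@H]1CC(C)=C[C@@H]2c1cc(OC)ccc1OC | intermediate
18 | cis-fused enedione dimethyl ether | CC(C)=CC[C@@]12C(=O)C=CC(=O)[C@@H]1CC(C)=C[C@@H]2c1cc(OC)ccc1OC | intermediate
19 | enedione quinone | CC(C)=CC[C@@]12C(=O)C=CC(=O)[C@@H]1CC(C)=C[C@@H]2C1=CC(=O)C=CC1=O | intermediate
20 | CNP0166383.1 | CC(C)=CC[C@@]12C(=O)C=CC(=O)[C@@]13CC(C)=C[C@@H]2c1c(O)ccc(O)c13 | target

**Totals:** 8 steps in all; the longest linear sequence is 8 steps.

**Three steps most likely to fail**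

*Step 6 (new ring expansion).* The risks are C-2 iodomethylation without ring closure, cyclopropanation of the alkenes, and ethyl addition to the product.
- The fallback uses known chemistry only. It sets out from 6, with 1 as the source of the dienophile, and drops the contracted ring.
- Compound 1 is mono-methylated (MeI, K2CO3) to 4-methoxyphenol F1, which is oxidised with PhI(OAc)2 in MeOH to 4,4-dimethoxycyclohexa-2,5-dienone F2.
- A BINOL–TiCl2(OiPr)2 cycloaddition with 6, using the enantiomer of BINOL that leads to the drawn product, gives the endo quinone-monoketal adduct F3. Normal enone regiochemistry places the free ketone next to the aryl-bearing side.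
- The single enolisable position of F3 is alkylated with KN(SiMe3)2 and 10 to give the angular prenyl ketal F4.
- Mild hydrolysis (aqueous oxalic acid on silica) comes back to the route at 18.

*Step 4 (regioselective vinylogous ester, on which the site of prenylation depends).* The fallback places the prenyl group on the dienophile instead. It sets out from 7 and 10.
- Br2 adds to 7 to give 4,5-dibromocyclopentane-1,3-dione F5, and Et3N eliminates it to 4-bromocyclopent-4-ene-1,3-dione F6.
- Compound 10 with zinc dust and LiCl gives 3-methylbut-2-enylzinc bromide F7.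
- A linear-selective Negishi coupling (Pd(OAc)2, CPhos, excess F7) gives 4-(3-methylbut-2-enyl)cyclopent-4-ene-1,3-dione F8.
- Cycloaddition of F8 with 6 joins the nucleophilic diene terminus to the unsubstituted alkene carbon in endo fashion and comes back to the route at 13.

*Step 8 (five-membered ring closure onto the quinone).* The competing reaction is deprotonation at the benzylic carbon. The fallback sets out from 18 and reverses the polarity.
- LiN(SiMe3)2 and Me3SiCl give the silyl dienol ether F9.
- PhI(OAc)2 with BF3·OEt2 forms an enolonium species, which the dimethoxyarene attacks intramolecularly to give the bridged dimethyl ether F10.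
- (NH4)2Ce(NO3)6 oxidises F10 to the bridged quinone F11.
- Na2S2O4 reduces F11 and comes back to the route at 20.

**Further compounds**
F1 | step 6 | 4-methoxyphenol | COc1ccc(O)cc1
F2 | step 6 | 4,4-dimethoxycyclohexa-2,5-dienone | COC1(OC)C=CC(=O)C=C1
F3 | step 6 | endo quinone-monoketal adduct | [C@@H]12C(=O)C=CC(OC)(OC)[C@@H]1CC(C)=C[C@@H]2c1cc(OC)ccc1OC
F4 | step 6 | angular prenyl ketal | CC(C)=CC[C@@]12C(=O)C=CC(OC)(OC)[C@@H]1CC(C)=C[C@@H]2c1cc(OC)ccc1OC
F5 | step 4 | 4,5-dibromocyclopentane-1,3-dione | O=C1CC(=O)C(Br)C1Br
F6 | step 4 | 4-bromocyclopent-4-ene-1,3-dione | O=C1CC(=O)C(Br)=C1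
F7 | step 4 | 3-methylbut-2-enylzinc bromide | CC(C)=CC[Zn]Br
F8 | step 4 | 4-(3-methylbut-2-enyl)cyclopent-4-ene-1,3-dione | CC(C)=CCC1=CC(=O)CC1=O
F9 | step 8 | trimethylsilyl dienol ether of 18 | CC(C)=CC[C@@]12C(=O)C=CC(O[Si](C)(C)C)=C1CC(C)=C[C@@H]2c1cc(OC)ccc1OC
F10 | step 8 | target dimethyl ether | CC(C)=CC[C@@]12C(=O)C=CC(=O)[C@@]13CC(C)=C[C@@H]2c1c(OC)ccc(OC)c13
F11 | step 8 | bridged quinone | CC(C)=CC[C@@]12C(=O)C=CC(=O)[C@@]13CC(C)=C[C@@H]2C1=C3C(=O)C=CC1=O
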